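## Retrosynthetic overview

1. Target 26 ⇒ tert-butyl ester 25 (acidolysis) ⇒ triol methyl ester 24: the seven-membered lactone is closed last, by transesterification of the allylic CH2OH onto the C2 ester of ring B.
2. Ring B ⇒ keto-enoate 22 + alkenylboronate 5. Key step: the β-carbon of an acrylate, made nucleophilic as an alkenyl-rhodium (a β-acyl vinyl anion equivalent), is joined to the β-carbon of an enoate; the rhodium enolate then closes the cyclohexane by aldol addition to the tethered ketone.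
3. Ring A ⇒ the same cascade in the mirror-image series (11 + 5 → 12), then loss of the ester carbon as CO2 through a β-lactone to give the cyclohexene acid 17.
4. The two halves are joined early: acid 17 is turned into acyloxymethyl vinyl ketone 20, so the C7 oxygen of ring B is never free.
5. Keto-enoates 11 and 22 ⇒ 3-methylbutanal + vinyl ketone (amine-catalysed Michael addition sets C4) + Wittig reagent. Ring order: ring A cyclohexane → ring A cyclohexene → ring B cyclohexane → oxepinone.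

Assumption: the SMILES is taken literally, so ring A (cyclohexene of the acyl group) and ring B (lactone-bearing cyclohexane) belong to opposite enantiomeric series at C3/C4 and are made with enantiomeric catalyst pairs; 1, 6 and 18 are treated as catalogue chemicals.

Conventions: in both six-membered rings C1 carries the CH2O group, C2 is the next carbon (ester-bearing in ring B, alkene CH in ring A), C3 carries the acrylate side chain, C4 the isopropyl group. TBSO = tert-butyldimethylsilyloxy. "Acyl A" = acyl group of acid 17. The ligand and amine enantiomers named below are assigned by analogy with published facial preferences, not verified for these substrates.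

## Route

Step 1
Reactants: 1 tert-butyl 2-(hydroxymethyl)prop-2-enoate
Product: 2 tert-butyl 2-[(tert-butyldimethylsilyloxy)methyl]prop-2-enoate
Conditions: TBSCl, imidazole, CH2Cl2, 0 → 23 °C
Reagents that add atoms: tert-butyldimethylsilyl chloride, CC(C)(C)[Si](C)(C)Cl
Why: Standard silylation of a primary allylic alcohol; no stereocentre is involved.

Step 2
Reactants: 2 tert-butyl 2-[(tert-butyldimethylsilyloxy)methyl]prop-2-enoate
Product: 4 tert-butyl (E)-3-bromo-2-[(tert-butyldimethylsilyloxy)methyl]prop-2-enoate, via dibromide 3 (not isolated)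
Conditions: Br2, CH2Cl2, 0 → 23 °C; then Et3N, 0 → 23 °C
Reagents that add atoms: bromine, BrBr
Why: Bromine addition then anti E2 dehydrobromination is expected to give mainly the E bromide (Br trans to the ester, cis to CH2OTBS), by analogy with methacrylate → (E)-3-bromomethacrylate; the minor Z isomer is removed by chromatography.

Step 3
Reactants: 4 tert-butyl (E)-3-bromo-2-[(tert-butyldimethylsilyloxy)methyl]prop-2-enoate
Product: 5 tert-butyl (E)-2-[(tert-butyldimethylsilyloxy)methyl]-3-(4,4,5,5-tetramethyl-1,3,2-dioxaborolan-2-yl)prop-2-enoate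
Conditions: B2pin2, PdCl2(PPh3)2 (3 mol %), PPh3, KOPh, toluene, 50 °C
Reagents that add atoms: bis(pinacolato)diboron, CC1(C)OB(OC1(C)C)B1OC(C)(C)C(C)(C)O1
Why: Miyaura borylation of an alkenyl bromide proceeds with retention of geometry, and the weak phenoxide base suppresses Suzuki homocoupling.

Step 4
Reactants: 6 2-(tert-butyldimethylsilyloxy)-N-methoxy-N-methylacetamide
Product: 8 1-(tert-butyldimethylsilyloxy)but-3-en-2-one, via magnesium chelate 7 (not isolated)
Conditions: CH2=CHMgBr, THF, −78 → 0 °C; poured into cold 1 M HCl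
Reagents that add atoms: vinylmagnesium bromide, C=C[Mg]Br
Why: Weinreb ketone synthesis; the stable chelate prevents over-addition and the cold acidic quench keeps the liberated amine from adding to the enone.

Step 5
Reactants: 9 3-methylbutanal; 8 1-(tert-butyldimethylsilyloxy)but-3-en-2-one
Product: 11 prop-2-enyl (2E,4S)-8-(tert-butyldimethylsilyloxy)-7-oxo-4-(propan-2-yl)oct-2-enoate, via aldehyde 10 (not isolated)
Conditions: (S)-2-[methoxy(diphenyl)methyl]pyrrolidine (10 mol %), ethyl 3,4-dihydroxybenzoate (20 mol %), 9 (3 equiv), 4 °C; excess 9 evaporated; then Ph3P=CHCO2CH2CH=CH2, CH2Cl2, 0 → 23 °C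
Reagents that add atoms: prop-2-enyl (triphenylphosphoranylidene)acetate, C=CCOC(=O)C=P(c1ccccc1)(c1ccccc1)c1ccccc1
Why: Enamine-catalysed Michael addition to the vinyl ketone (the E-enamine is attacked on the face away from the diarylmethyl group, setting C4 as S) followed by in-situ Wittig olefination with a stabilised ylide, which gives the E-enoate before the α-stereocentre can epimerise.

Step 6
Reactants: 11 prop-2-enyl (2E,4S)-8-(tert-butyldimethylsilyloxy)-7-oxo-4-(propan-2-yl)oct-2-enoate; 5 tert-butyl (E)-2-[(tert-butyldimethylsilyloxy)methyl]-3-(4,4,5,5-tetramethyl-1,3,2-dioxaborolan-2-yl)prop-2-enoate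
Product: 12 prop-2-enyl (1S,2R,5S,6S)-6-[(E)-3-tert-butoxy-3-oxo-2-(TBSO-methyl)prop-1-enyl]-2-hydroxy-5-(propan-2-yl)-2-(TBSO-methyl)cyclohexane-1-carboxylate
Conditions: 5 (2.5 equiv), [Rh(OH)((S)-BINAP)]2 (3 mol %), K3PO4 (0.5 equiv), dioxane/H2O 10:1, 50 °C
Reagents that add atoms: none
Why: Proposed new method: transmetalation of 5 to the monovalent rhodium hydroxide gives a β-rhoda-acrylate (a β-acyl vinyl anion equivalent) that inserts the enoate at C3 on the face chosen by (S)-BINAP (catalyst control over the C4 centre, giving the 3,4-cis pair), and the Z oxa-π-allyl rhodium enolate then adds to the tethered ketone through a chair Zimmerman–Traxler transition state that puts the C2 ester trans to the C3 side chain and cis to the C1 hydroxyl; the closest known reactions are the Hayashi–Miyaura asymmetric 1,4-addition of alkenylboron reagents to enoates and the rhodium/BINAP tandem conjugate addition–aldol cyclisation of keto-enones with arylboronic acids.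

Step 7
Reactants: 12 prop-2-enyl (1S,2R,5S,6S)-6-[(E)-3-tert-butoxy-3-oxo-2-(TBSO-methyl)prop-1-enyl]-2-hydroxy-5-(propan-2-yl)-2-(TBSO-methyl)cyclohexane-1-carboxylate
Product: 13 (1S,2R,5S,6S)-6-[(E)-3-tert-butoxy-3-oxo-2-(TBSO-methyl)prop-1-enyl]-2-hydroxy-5-(propan-2-yl)-2-(TBSO-methyl)cyclohexane-1-carboxylic acid
Conditions: Pd(PPh3)4 (5 mol %), morpholine, THF, 23 °C; aq. citric acid wash
Reagents that add atoms: none
Why: Tsuji–Trost deallylation with zerovalent palladium is neutral, so the tertiary aldol does not undergo retro-aldol and the tert-butyl ester and silyl ethers are untouched.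

Step 8
Reactants: 13 (1S,2R,5S,6S)-6-[(E)-3-tert-butoxy-3-oxo-2-(TBSO-methyl)prop-1-enyl]-2-hydroxy-5-(propan-2-yl)-2-(TBSO-methyl)cyclohexane-1-carboxylic acid
Product: 15 tert-butyl (E)-2-(TBSO-methyl)-3-[(1R,6S)-6-(propan-2-yl)-3-(TBSO-methyl)cyclohex-2-en-1-yl]prop-2-enoate, via beta-lactone 14 (not isolated)
Conditions: PhSO2Cl, pyridine, 0 → 23 °C; then xylene, 135 °C
Reagents that add atoms: none
Why: Adam β-lactonisation by carboxyl activation (possible because OH and CO2H are cis) followed by stereospecific thermal [2+2] cycloreversion with loss of CO2 places the alkene only between C1 and C2 and leaves C3 and C4 untouched.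

Step 9
Reactants: 15 tert-butyl (E)-2-(TBSO-methyl)-3-[(1R,6S)-6-(propan-2-yl)-3-(TBSO-methyl)cyclohex-2-en-1-yl]prop-2-enoate
Product: 17 (E)-2-(TBSO-methyl)-3-[(1R,6S)-6-(propan-2-yl)-3-(TBSO-methyl)cyclohex-2-en-1-yl]prop-2-enoic acid, via trimethylsilyl ester 16 (not isolated)
Conditions: TMSOTf, 2,6-lutidine, CH2Cl2, 0 °C; then pH 5 aqueous buffer
Reagents that add atoms: none
Why: Silyl triflate-mediated cleavage of the tert-butyl ester (loss of isobutene, silyl ester hydrolysed on work-up) spares the two primary TBS ethers.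

Step 10
Reactants: 17 (E)-2-(TBSO-methyl)-3-[(1R,6S)-6-(propan-2-yl)-3-(TBSO-methyl)cyclohex-2-en-1-yl]prop-2-enoic acid; 18 1,4-dibromobutan-2-one
Product: 20 2-oxobut-3-enyl (E)-2-(TBSO-methyl)-3-[(1R,6S)-6-(propan-2-yl)-3-(TBSO-methyl)cyclohex-2-en-1-yl]prop-2-enoate, via bromoethyl ketone 19 (not isolated)
Conditions: 18 (1.5 equiv), i-Pr2NEt, MeCN, 0 °C; then Et3N, 0 → 23 °C
Reagents that add atoms: none
Why: Carboxylate SN2 displacement at the activated α-bromoketone carbon followed by E1cB loss of HBr from the β-bromoketone gives the vinyl ketone without any carboxyl activation.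

Step 11
Reactants: 9 3-methylbutanal; 20 2-oxobut-3-enyl (E)-2-(TBSO-methyl)-3-[(1R,6S)-6-(propan-2-yl)-3-(TBSO-methyl)cyclohex-2-en-1-yl]prop-2-enoate
Product: 22 methyl (2E,4R)-8-(acyl A-oxy)-7-oxo-4-(propan-2-yl)oct-2-enoate, via aldehyde 21 (not isolated)
Conditions: (R)-2-[methoxy(diphenyl)methyl]pyrrolidine (10 mol %), ethyl 3,4-dihydroxybenzoate (20 mol %), 9 (3 equiv), CH2Cl2, 4 °C; excess 9 evaporated; then Ph3P=CHCO2Me, CH2Cl2, 0 → 23 °C
Reagents that add atoms: methyl (triphenylphosphoranylidene)acetate, COC(=O)C=P(c1ccccc1)(c1ccccc1)c1ccccc1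
Why: The same enamine Michael addition/Wittig sequence as step 5 with the mirror-image amine sets C4 of ring B as R; the hindered trisubstituted acrylate of acyl A is inert to the enamine and the ylide.

Step 12
Reactants: 22 methyl (2E,4R)-8-(acyl A-oxy)-7-oxo-4-(propan-2-yl)oct-2-enoate; 5 tert-butyl (E)-2-[(tert-butyldimethylsilyloxy)methyl]-3-(4,4,5,5-tetramethyl-1,3,2-dioxaborolan-2-yl)prop-2-enoate
Product: 23 methyl (1R,2S,5R,6R)-2-[(acyl A-oxy)methyl]-6-[(E)-3-tert-butoxy-3-oxo-2-(TBSO-methyl)prop-1-enyl]-2-hydroxy-5-(propan-2-yl)cyclohexane-1-carboxylate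
Conditions: 5 (2.5 equiv), [Rh(OH)((R)-BINAP)]2 (3 mol %), K3PO4 (0.5 equiv), dioxane/H2O 10:1, 50 °C
Reagents that add atoms: none
Why: Proposed new method: the same alkenyl-rhodium 1,4-addition/Zimmerman–Traxler aldol cascade as step 6 with the mirror-image ligand sets C3 (cis to isopropyl), C2 (ester trans to the side chain) and C1 (OH cis to the ester) of ring B in one operation, and the α,β-disubstituted acrylate of acyl A is too hindered to insert; closest known reactions are the Hayashi–Miyaura 1,4-addition to enoates and the rhodium/BINAP conjugate addition–aldol cyclisation of keto-enones.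

Step 13
Reactants: 23 methyl (1R,2S,5R,6R)-2-[(acyl A-oxy)methyl]-6-[(E)-3-tert-butoxy-3-oxo-2-(TBSO-methyl)prop-1-enyl]-2-hydroxy-5-(propan-2-yl)cyclohexane-1-carboxylate
Product: 25 tert-butyl ester of the target (seven-membered lactone closed; all silyl groups removed), via triol 24 (not isolated)
Conditions: HF·pyridine, pyridine/THF, 0 → 23 °C; then CSA (10 mol %), 4 Å MS, toluene, 50 °C
Reagents that add atoms: none
Why: Fluoride desilylation frees three primary alcohols, of which only the side-chain CH2OH, held next to the C2 ester by the cis alkene and the trans-diequatorial ring bonds, can lactonise (acid-catalysed transesterification, methanol trapped by sieves); the C7 oxygen is already acylated, so no γ-lactone can form.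

Step 14
Reactants: 25 tert-butyl ester of the target
Product: 26 CNP0361406.11
Conditions: TFA/CH2Cl2/H2O 25:73:2, 0 → 23 °C
Reagents that add atoms: none
Why: Acidolysis of the tert-butyl ester (loss of isobutene) frees the acrylic acid; the tertiary alcohol is flanked by electron-withdrawing groups and should not ionise.

## Compound list

1 | tert-butyl 2-(hydroxymethyl)prop-2-enoate | C=C(CO)C(=O)OC(C)(C)C | starting material
2 | tert-butyl 2-[(tert-butyldimethylsilyloxy)methyl]prop-2-enoate | C=C(CO[Si](C)(C)C(C)(C)C)C(=O)OC(C)(C)C | intermediate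
3 | tert-butyl 2,3-dibromo-2-[(tert-butyldimethylsilyloxy)methyl]propanoate (racemic) | CC(C)(C)OC(=O)C(Br)(CBr)CO[Si](C)(C)C(C)(C)C | intermediate
4 | tert-butyl (E)-3-bromo-2-[(tert-butyldimethylsilyloxy)methyl]prop-2-enoate (Br trans to ester) | CC(C)(C)OC(=O)/C(CO[Si](C)(C)C(C)(C)C)=C/Br | intermediate
5 | tert-butyl (E)-2-[(tert-butyldimethylsilyloxy)methyl]-3-(4,4,5,5-tetramethyl-1,3,2-dioxaborolan-2-yl)prop-2-enoate (B trans to ester) | CC(C)(C)OC(=O)/C(CO[Si](C)(C)C(C)(C)C)=C/B1OC(C)(C)C(C)(C)O1 | intermediate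
6 | 2-(tert-butyldimethylsilyloxy)-N-methoxy-N-methylacetamide | CON(C)C(=O)CO[Si](C)(C)C(C)(C)C | starting material
7 | bromomagnesium 1-(tert-butyldimethylsilyloxy)-2-[methoxy(methyl)amino]but-3-en-2-olate | C=CC(O[Mg]Br)(CO[Si](C)(C)C(C)(C)C)N(C)OC | intermediate
8 | 1-(tert-butyldimethylsilyloxy)but-3-en-2-one | C=CC(=O)CO[Si](C)(C)C(C)(C)C | intermediate
9 | 3-methylbutanal | CC(C)CC=O | starting material
10 | (2S)-6-(tert-butyldimethylsilyloxy)-5-oxo-2-(propan-2-yl)hexanal | O=C[C@H](C(C)C)CCC(=O)CO[Si](C)(C)C(C)(C)C | intermediate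
11 | prop-2-enyl (2E,4S)-8-(tert-butyldimethylsilyloxy)-7-oxo-4-(propan-2-yl)oct-2-enoate | C=CCOC(=O)/C=C/[C@H](C(C)C)CCC(=O)CO[Si](C)(C)C(C)(C)C | intermediate
12 | prop-2-enyl (1S,2R,5S,6S)-6-[(E)-3-tert-butoxy-3-oxo-2-(TBSO-methyl)prop-1-enyl]-2-hydroxy-5-(propan-2-yl)-2-(TBSO-methyl)cyclohexane-1-carboxylate (OH cis to ester; side chain trans to ester, cis to isopropyl) | CC(C)[C@@H]1CC[C@](O)(CO[Si](C)(C)C(C)(C)C)[C@@H](C(=O)OCC=C)[C@@H]1/C=C(/C(=O)OC(C)(C)C)CO[Si](C)(C)C(C)(C)C | intermediate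
13 | (1S,2R,5S,6S)-6-[(E)-3-tert-butoxy-3-oxo-2-(TBSO-methyl)prop-1-enyl]-2-hydroxy-5-(propan-2-yl)-2-(TBSO-methyl)cyclohexane-1-carboxylic acid | CC(C)[C@@H]1CC[C@](O)(CO[Si](C)(C)C(C)(C)C)[C@@H](C(=O)O)[C@@H]1/C=C(/C(=O)OC(C)(C)C)CO[Si](C)(C)C(C)(C)C | intermediate
14 | tert-butyl (E)-2-(TBSO-methyl)-3-[(1S,2S,3S,6R)-8-oxo-3-(propan-2-yl)-6-(TBSO-methyl)-7-oxabicyclo[4.2.0]octan-2-yl]prop-2-enoate (cis-fused β-lactone) | CC(C)[C@@H]1CC[C@@]2(CO[Si](C)(C)C(C)(C)C)OC(=O)[C@H]2[C@@H]1/C=C(/C(=O)OC(C)(C)C)CO[Si](C)(C)C(C)(C)C | intermediate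
15 | tert-butyl (E)-2-(TBSO-methyl)-3-[(1R,6S)-6-(propan-2-yl)-3-(TBSO-methyl)cyclohex-2-en-1-yl]prop-2-enoate | CC(C)[C@@H]1CCC(CO[Si](C)(C)C(C)(C)C)=C[C@@H]1/C=C(/C(=O)OC(C)(C)C)CO[Si](C)(C)C(C)(C)C | intermediate
16 | trimethylsilyl (E)-2-(TBSO-methyl)-3-[(1R,6S)-6-(propan-2-yl)-3-(TBSO-methyl)cyclohex-2-en-1-yl]prop-2-enoate | CC(C)[C@@H]1CCC(CO[Si](C)(C)C(C)(C)C)=C[C@@H]1/C=C(/C(=O)O[Si](C)(C)C)CO[Si](C)(C)C(C)(C)C | intermediate
17 | (E)-2-(TBSO-methyl)-3-[(1R,6S)-6-(propan-2-yl)-3-(TBSO-methyl)cyclohex-2-en-1-yl]prop-2-enoic acid | CC(C)[C@@H]1CCC(CO[Si](C)(C)C(C)(C)C)=C[C@@H]1/C=C(/C(=O)O)CO[Si](C)(C)C(C)(C)C | intermediate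
18 | 1,4-dibromobutan-2-one | BrCCC(=O)CBr | starting material
19 | 4-bromo-2-oxobutyl ester of acid 17 | BrCCC(=O)COC(=O)/C(=C/[C@H]1C=C(CO[Si](C)(C)C(C)(C)C)CC[C@H]1C(C)C)CO[Si](C)(C)C(C)(C)C | intermediate
20 | 2-oxobut-3-enyl ester of acid 17 | C=CC(=O)COC(=O)/C(=C/[C@H]1C=C(CO[Si](C)(C)C(C)(C)C)CC[C@H]1C(C)C)CO[Si](C)(C)C(C)(C)C | intermediate
21 | (5R)-5-formyl-6-methyl-2-oxoheptyl ester of acid 17 | O=C[C@@H](C(C)C)CCC(=O)COC(=O)/C(=C/[C@H]1C=C(CO[Si](C)(C)C(C)(C)C)CC[C@H]1C(C)C)CO[Si](C)(C)C(C)(C)C | intermediate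
22 | methyl (2E,4R)-8-(acyl A-oxy)-7-oxo-4-(propan-2-yl)oct-2-enoate | COC(=O)/C=C/[C@@H](C(C)C)CCC(=O)COC(=O)/C(=C/[C@H]1C=C(CO[Si](C)(C)C(C)(C)C)CC[C@H]1C(C)C)CO[Si](C)(C)C(C)(C)C | intermediate
23 | methyl (1R,2S,5R,6R)-2-[(acyl A-oxy)methyl]-6-[(E)-3-tert-butoxy-3-oxo-2-(TBSO-methyl)prop-1-enyl]-2-hydroxy-5-(propan-2-yl)cyclohexane-1-carboxylate | CC(C)[C@H]1CC[C@@](O)(COC(=O)/C(=C/[C@H]2C=C(CO[Si](C)(C)C(C)(C)C)CC[C@H]2C(C)C)CO[Si](C)(C)C(C)(C)C)[C@H](C(=O)OC)[C@H]1/C=C(/C(=O)OC(C)(C)C)CO[Si](C)(C)C(C)(C)C | intermediate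
24 | desilylated 23 (three free primary alcohols; methyl and tert-butyl esters intact) | CC(C)[C@H]1CC[C@@](O)(COC(=O)/C(=C/[C@H]2C=C(CO)CC[C@H]2C(C)C)CO)[C@H](C(=O)OC)[C@H]1/C=C(/C(=O)OC(C)(C)C)CO | intermediate
25 | tert-butyl (5aR,6R,9S,9aR)-9-hydroxy-9-({[(2E)-2-(hydroxymethyl)-3-[(1R,6S)-3-(hydroxymethyl)-6-(propan-2-yl)cyclohex-2-en-1-yl]prop-2-enoyl]oxy}methyl)-1-oxo-6-(propan-2-yl)-1,3,5a,6,7,8,9,9a-octahydro-2-benzoxepine-4-carboxylate | CC(C)[C@H]1CC[C@@](O)(COC(=O)/C(=C/[C@H]2C=C(CO)CC[C@H]2C(C)C)CO)[C@@H]2C(=O)OCC(C(=O)OC(C)(C)C)=C[C@@H]12 | intermediate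
26 | CNP0361406.11: (5aR,6R,9S,9aR)-9-hydroxy-9-({[(2E)-2-(hydroxymethyl)-3-[(1R,6S)-3-(hydroxymethyl)-6-(propan-2-yl)cyclohex-2-en-1-yl]prop-2-enoyl]oxy}methyl)-1-oxo-6-(propan-2-yl)-1,3,5a,6,7,8,9,9a-octahydro-2-benzoxepine-4-carboxylic acid | CC(C)[C@H]1CC[C@@](O)(COC(=O)/C(=C/[C@H]2C=C(CO)CC[C@H]2C(C)C)CO)[C@@H]2C(=O)OCC(C(=O)O)=C[C@@H]12 | target

## Step count and risks

Total steps: 14. Longest linear sequence: 12 steps (1, 2, 3, 6, 7, 8, 9, 10, 11, 12, 13, 14).

Most likely to fail: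

**Step 6 (first run of the key cascade).** The rhodium enolate may be protonated before it cyclises, because the aldol chair needs the isopropyl group axial. The fallback sets out from 11 and comes back at 14. The rhodium addition of 5 is run deliberately wet so that it stops at the open-chain 1,4-adduct F1. Its allyl ester is removed (Pd(PPh3)4, morpholine) to give keto acid F2. The ring is then closed by a nucleophile-catalysed aldol-lactonisation through an ammonium enolate (2-chloro-1-methylpyridinium iodide, 4-pyrrolidinopyridine, i-Pr2NEt, CH2Cl2). This gives the cis-fused β-lactone 14 directly, which is heated as in step 8.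

**Step 12 (second run, on the advanced substrate).** The electron-poor alkenylboronate may not transmetalate to rhodium or insert at the hindered C3. The fallback sets out from 22 (with bromide 4) and comes back at 23. The same two carbons are joined reductively instead: divalent nickel catalysis (NiCl2(dme), neocuproine), Mn powder and Et3SiCl in DMF couple 4 with the enoate to give the silyl ketene acetal F3. An intramolecular Mukaiyama aldol (BF3·OEt2, CH2Cl2, −78 °C) then closes ring B to 23. Here C3 is set by the substrate only, so the C3 epimers would have to be separated. The same fallback serves step 6 if transmetalation is the problem there.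

**Step 13 (seven-membered lactone).** Transesterification of a hindered methyl ester to an ε-lactone may be slow or stop at equilibrium. The fallback sets out from 23 and comes back at 25, using a strained acyl donor instead. The methyl ester is hydrolysed selectively with Me3SnOH (1,2-dichloroethane, 70 °C) to acid F4. PhSO2Cl/pyridine closes the cis β-lactone F5. HF·pyridine then frees the alcohols to give F6, in which the side-chain CH2OH opens the β-lactone by ring-expanding acyl transfer to give 25 and release the tertiary alcohol.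

Further compounds
F1 | step 6 | prop-2-enyl (3S,4S)-3-[(E)-3-tert-butoxy-3-oxo-2-(TBSO-methyl)prop-1-enyl]-8-(tert-butyldimethylsilyloxy)-7-oxo-4-(propan-2-yl)octanoate (open-chain 1,4-adduct) | C=CCOC(=O)C[C@H](/C=C(/C(=O)OC(C)(C)C)CO[Si](C)(C)C(C)(C)C)[C@H](C(C)C)CCC(=O)CO[Si](C)(C)C(C)(C)C
F2 | step 6 | (3S,4S)-3-[(E)-3-tert-butoxy-3-oxo-2-(TBSO-methyl)prop-1-enyl]-8-(tert-butyldimethylsilyloxy)-7-oxo-4-(propan-2-yl)octanoic acid | OC(=O)C[C@H](/C=C(/C(=O)OC(C)(C)C)CO[Si](C)(C)C(C)(C)C)[C@H](C(C)C)CCC(=O)CO[Si](C)(C)C(C)(C)C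
F3 | step 12 | methyl triethylsilyl ketene acetal of the open-chain 1,4-adduct of 22 (3R,4R; ketene acetal geometry not defined) | COC(O[Si](CC)(CC)CC)=C[C@@H](/C=C(/C(=O)OC(C)(C)C)CO[Si](C)(C)C(C)(C)C)[C@@H](C(C)C)CCC(=O)COC(=O)/C(=C/[C@H]1C=C(CO[Si](C)(C)C(C)(C)C)CC[C@H]1C(C)C)CO[Si](C)(C)C(C)(C)C
F4 | step 13 | carboxylic acid corresponding to methyl ester 23 | CC(C)[C@H]1CC[C@@](O)(COC(=O)/C(=C/[C@H]2C=C(CO[Si](C)(C)C(C)(C)C)CC[C@H]2C(C)C)CO[Si](C)(C)C(C)(C)C)[C@H](C(=O)O)[C@H]1/C=C(/C(=O)OC(C)(C)C)CO[Si](C)(C)C(C)(C)C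
F5 | step 13 | cis-fused β-lactone of F4 (7-oxabicyclo[4.2.0]octan-8-one, silyl ethers intact) | CC(C)[C@H]1CC[C@]2(COC(=O)/C(=C/[C@H]3C=C(CO[Si](C)(C)C(C)(C)C)CC[C@H]3C(C)C)CO[Si](C)(C)C(C)(C)C)OC(=O)[C@@H]2[C@H]1/C=C(/C(=O)OC(C)(C)C)CO[Si](C)(C)C(C)(C)C
F6 | step 13 | desilylated β-lactone (three free primary alcohols) | CC(C)[C@H]1CC[C@]2(COC(=O)/C(=C/[C@H]3C=C(CO)CC[C@H]3C(C)C)CO)OC(=O)[C@@H]2[C@H]1/C=C(/C(=O)OC(C)(C)C)CO
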